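**Plan**

- Numbering: isochromene numbering, unprimed for the quinone-methide half, primed for the lactone half.
- Retrosynthesis: the quinone methide is traced back to a 1-ethoxy acetal carrying boron at C8. The unprimed carbocycle is then cut at C7–C8 and C4a–C8a in one operation, giving a 2-pyrone with a tethered alkynylboronate. Further cuts are the acetal C1–O bond, the pyrone C3–CH2 bridge bond, and the acyl–carbon bonds joining one chiral acyl unit to two keto-ester nucleophiles.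
- Enabling feature: C4a, C5(Me), C6(O) and C7(CH2Ar) of the unprimed carbocycle are C6, C5, C4(O) and C3 of a 4-oxygenated 2-pyrone whose O1–C2(=O) bridge leaves as CO2. C8a and C8 are the two alkyne carbons, C1 is the acetal carbon of the tether, and the C8–B bond becomes C8–O.
- Forward: one Weinreb amide gives the pyrone and, by aldol aromatisation then lactonisation, the primed dihydroisocoumarin (benzene ring first, lactone ring second). A Mannich base/ortho-quinone methide joins the two at pyrone C3. Acetylation and acetal exchange attach the dienophile, the cycloaddition closes the dihydropyran and the benzene ring together, and oxidation/acid unveil the quinone methide.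
- Stereochemistry: C3 (= C3') is bought with ethyl (R)-3-hydroxybutanoate. C4 (= C4') is set anti to it by Fráter–Seebach methylation (substrate control), and the pair serves both halves. No later step makes or touches a lasting stereocenter.

Key step: step 12

Remark: the alkynylboronate acetal used in step 11 is taken as a purchasable reagent (otherwise one step from 3,3-diethoxyprop-1-yne by lithiation and borylation), and the ethoxy-acetal carbon introduced there is carried as a mixture of epimers because it becomes sp2 in the last step.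

**Route**

Step 1
Reactants: 1 ethyl (3R)-3-hydroxybutanoate
Product: 2 ethyl (2R,3R)-3-hydroxy-2-methylbutanoate
Conditions: LiN(iPr)2 (2.2 equiv), THF, −78 → −20 °C; MeI, DMPU, −78 → 0 °C; aq. NH4Cl
Reagents that add atoms: iodomethane, CI
Why: Fráter–Seebach alkylation, in which the chelated lithium alkoxide–enolate dianion is methylated on the face away from the C3 methyl group, so the new stereocenter should be set anti to the bought carbinol center.

Step 2
Reactants: 2 ethyl (2R,3R)-3-hydroxy-2-methylbutanoate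
Product: 3 ethyl (2R,3R)-2-methyl-3-[(triethylsilyl)oxy]butanoate
Conditions: Et3SiCl, imidazole, CH2Cl2, 0 °C → rt
Reagents that add atoms: chlorotriethylsilane, CC[Si](Cl)(CC)CC
Why: Standard silylation of a secondary alcohol; the triethylsilyl ether masks the oxygen through the enolate steps and later serves as the oxygen nucleophile of step 11.

Step 3
Reactants: 3 ethyl (2R,3R)-2-methyl-3-[(triethylsilyl)oxy]butanoate
Product: 4 (2R,3R)-N-methoxy-N,2-dimethyl-3-[(triethylsilyl)oxy]butanamide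
Conditions: MeNH(OMe)·HCl, iPrMgCl, THF, −20 → 0 °C
Reagents that add atoms: N,O-dimethylhydroxylamine hydrochloride, CNOC.Cl
Why: Direct ester-to-Weinreb-amide conversion with the magnesium amide, which is too weakly basic to epimerise the α-stereocenter and gives an acyl donor that stops at the ketone stage.

Step 4
Reactants: 4 (2R,3R)-N-methoxy-N,2-dimethyl-3-[(triethylsilyl)oxy]butanamide; 5 methyl 3-oxopentanoate
Product: 7 4-hydroxy-5-methyl-6-{(2R,3R)-3-[(triethylsilyl)oxy]butan-2-yl}-2H-pyran-2-one, via diketo ester 6 (not isolated)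
Conditions: 5, LiN(iPr)2 (2.1 equiv), THF, 0 °C; then 4, −78 → 0 °C; aq. NH4Cl; crude 6, DBU, toluene, 110 °C
Reagents that add atoms: none
Why: Weiler dianion acylation at the γ-carbon (Claisen type, the Weinreb chelate preventing over-addition) followed by DBU-mediated enol-lactonisation of the 3,5-diketo ester should give the 4-hydroxy-2-pyrone, the two stereocenters lying away from the far more acidic 1,3-dicarbonyl positions.

Step 5
Reactants: 8 2,2,6-trimethyl-4H-1,3-dioxin-4-one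
Product: 9 2,2-dimethyl-6-(2-oxobutyl)-4H-1,3-dioxin-4-one
Conditions: LiN(SiMe3)2 (2 equiv), THF, −78 °C; EtCOCl (1 equiv); aq. NH4Cl
Reagents that add atoms: propanoyl chloride, CCC(=O)Cl
Why: γ-Acylation of the lithium dienolate of the dioxinone (vinylogous Claisen condensation), with the second equivalent of base covering the more acidic product.

Step 6
Reactants: 9 2,2-dimethyl-6-(2-oxobutyl)-4H-1,3-dioxin-4-one; 4 (2R,3R)-N-methoxy-N,2-dimethyl-3-[(triethylsilyl)oxy]butanamide
Product: 10 6-{(5R,6R)-3,5-dimethyl-2,4-dioxo-6-[(triethylsilyl)oxy]heptyl}-2,2-dimethyl-4H-1,3-dioxin-4-one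
Conditions: 9, LiN(iPr)2 (2.1 equiv), THF, −78 °C; then 4, −78 → −40 °C; aq. NH4Cl
Reagents that add atoms: none
Why: The keto-dioxinone dianion should react at its terminal (ethyl) carbon with the Weinreb amide in a Claisen-type acylation, bringing the same anti stereodiad into the second half.

Step 7
Reactants: 10 6-{(5R,6R)-3,5-dimethyl-2,4-dioxo-6-[(triethylsilyl)oxy]heptyl}-2,2-dimethyl-4H-1,3-dioxin-4-one
Product: 12 (3R,4S)-6,8-dihydroxy-3,4,5-trimethyl-3,4-dihydro-1H-isochromen-1-one, via benzodioxinone 11 (not isolated)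
Conditions: Et3N (0.3 equiv), CH2Cl2, rt; then HCl in MeOH, rt → 50 °C
Reagents that add atoms: none
Why: Biomimetic polyketide aromatisation, in which base triggers the intramolecular aldol of the dioxinone α-carbon onto the distal ketone, and acid then completes dehydration to the resorcylate, removes the silyl group and lets the freed alcohol displace acetone by intramolecular transacylation with retention at the carbinol carbon.

Step 8
Reactants: 12 (3R,4S)-6,8-dihydroxy-3,4,5-trimethyl-3,4-dihydro-1H-isochromen-1-one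
Product: 13 (3R,4S)-7-[(dimethylamino)methyl]-6,8-dihydroxy-3,4,5-trimethyl-3,4-dihydro-1H-isochromen-1-one
Conditions: CH2=NMe2+ I−, Et3N, CH2Cl2, 0 °C → rt
Reagents that add atoms: N,N-dimethylmethyleneiminium iodide (Eschenmoser's salt), C=[N+](C)C.[I-]
Why: Phenol Mannich reaction; C7' is the only free ring position and lies ortho to both hydroxyls, so the aminomethylation is regiochemically unambiguous.

Step 9
Reactants: 13 (3R,4S)-7-[(dimethylamino)methyl]-6,8-dihydroxy-3,4,5-trimethyl-3,4-dihydro-1H-isochromen-1-one; 7 4-hydroxy-5-methyl-6-{(2R,3R)-3-[(triethylsilyl)oxy]butan-2-yl}-2H-pyran-2-one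
Product: 15 3-{[(3R,4S)-6,8-dihydroxy-3,4,5-trimethyl-1-oxo-3,4-dihydro-1H-isochromen-7-yl]methyl}-4-hydroxy-5-methyl-6-{(2R,3R)-3-[(triethylsilyl)oxy]butan-2-yl}-2H-pyran-2-one, via ortho-quinone methide 14 (not isolated)
Conditions: toluene, 100 °C, N2 stream
Reagents that add atoms: none
Why: Thermal loss of dimethylamine should give the ortho-quinone methide, which is captured at the nucleophilic C3 of the 4-hydroxy-2-pyrone (Michael addition of a vinylogous acid) to form the CH2 bridge.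

Step 10
Reactants: 15 3-{[(3R,4S)-6,8-dihydroxy-3,4,5-trimethyl-1-oxo-3,4-dihydro-1H-isochromen-7-yl]methyl}-4-hydroxy-5-methyl-6-{(2R,3R)-3-[(triethylsilyl)oxy]butan-2-yl}-2H-pyran-2-one
Product: 16 (3R,4S)-7-[(4-acetoxy-5-methyl-2-oxo-6-{(2R,3R)-3-[(triethylsilyl)oxy]butan-2-yl}-2H-pyran-3-yl)methyl]-3,4,5-trimethyl-1-oxo-3,4-dihydro-1H-isochromene-6,8-diyl diacetate
Conditions: Ac2O, pyridine, DMAP (cat.), CH2Cl2, 0 °C → rt
Reagents that add atoms: acetic anhydride, CC(=O)OC(C)=O
Why: Exhaustive O-acetylation under DMAP catalysis removes every acidic OH that could later protonate the alkynyl C–B bond or the acetal, and pyrone C3 and C5 are both substituted so no O-to-C acyl shift can follow.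

Step 11
Reactants: 16 (3R,4S)-7-[(4-acetoxy-5-methyl-2-oxo-6-{(2R,3R)-3-[(triethylsilyl)oxy]butan-2-yl}-2H-pyran-3-yl)methyl]-3,4,5-trimethyl-1-oxo-3,4-dihydro-1H-isochromene-6,8-diyl diacetate; 17 2-(3,3-diethoxyprop-1-yn-1-yl)-4,4,5,5-tetramethyl-1,3,2-dioxaborolane
Product: 18 (3R,4S)-7-{[4-acetoxy-6-((2R,3R)-3-{[1-ethoxy-3-(4,4,5,5-tetramethyl-1,3,2-dioxaborolan-2-yl)prop-2-yn-1-yl]oxy}butan-2-yl)-5-methyl-2-oxo-2H-pyran-3-yl]methyl}-3,4,5-trimethyl-1-oxo-3,4-dihydro-1H-isochromene-6,8-diyl diacetate (two epimers at the acetal carbon)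
Conditions: 17 (3 equiv), Me3SiOTf (0.2 equiv), CH2Cl2, −78 → −40 °C; Et3N quench
Reagents that add atoms: none
Why: Lewis-acid-catalysed transacetalisation of a silyl ether (Noyori-type exchange), in which Me3SiOTf ionises the diethyl acetal to an alkynyl oxocarbenium ion that the silyl ether oxygen captures with loss of the silyl group, so the dienophile is attached without a free alcohol or a base; the new acetal center forms unselectively, which is without consequence.

Step 12
Reactants: 18 (3R,4S)-7-{[4-acetoxy-6-((2R,3R)-3-{[1-ethoxy-3-(4,4,5,5-tetramethyl-1,3,2-dioxaborolan-2-yl)prop-2-yn-1-yl]oxy}butan-2-yl)-5-methyl-2-oxo-2H-pyran-3-yl]methyl}-3,4,5-trimethyl-1-oxo-3,4-dihydro-1H-isochromene-6,8-diyl diacetate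
Product: 20 (3R,4S)-7-{[(3R,4S)-6-acetoxy-1-ethoxy-3,4,5-trimethyl-8-(4,4,5,5-tetramethyl-1,3,2-dioxaborolan-2-yl)-3,4-dihydro-1H-isochromen-7-yl]methyl}-3,4,5-trimethyl-1-oxo-3,4-dihydro-1H-isochromene-6,8-diyl diacetate, via oxabicyclooctadienone cycloadduct 19 (not isolated)
Conditions: o-dichlorobenzene (0.01 M), BHT (cat.), 180 °C, sealed tube
Reagents that add atoms: none
Why: Thermal intramolecular [4+2] cycloaddition of the alkynylboronate across C3 and C6 of the 2-pyrone gives the 2-oxabicyclo[2.2.2]octadienone 19, which expels CO2 by retro-[4+2] and so leaves the benzene ring with both new C–C bonds in place (pyrone C6 to the acetal-bearing alkyne carbon, pyrone C3 to the boron-bearing alkyne carbon). The closest known reaction type is the Diels–Alder/cycloreversion of 2-pyrones with alkynylboronic esters to arylboronic esters, run here intramolecularly as in tethered pyrone–alkyne benzannulations. The carbocycle closes by the concerted [4+2] itself and becomes aromatic when the lactone bridge leaves; the dihydropyran closes as the tether ring of a type 1 intramolecular Diels–Alder reaction, a 6-exo-dig closure through the four-atom C–C–O–C tether. No new stereocenter survives, because the two bridgeheads of 19 become sp2 carbons on CO2 loss, C3 and C4 are untouched, and the acetal carbon stays an inconsequential epimeric mixture. The only selectivity needed is regiochemical (boron next to the benzyl-bearing carbon), and the tether secures it by allowing a single orientation. The earlier acetylation of all acidic OH groups should keep the alkynyl C–B bond from protonolysis at 180 °C.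

Step 13
Reactants: 20 (3R,4S)-7-{[(3R,4S)-6-acetoxy-1-ethoxy-3,4,5-trimethyl-8-(4,4,5,5-tetramethyl-1,3,2-dioxaborolan-2-yl)-3,4-dihydro-1H-isochromen-7-yl]methyl}-3,4,5-trimethyl-1-oxo-3,4-dihydro-1H-isochromene-6,8-diyl diacetate
Product: 22 dicitrinone G, (3R,4S)-6,8-dihydroxy-7-{[(3R,4S)-6-hydroxy-3,4,5-trimethyl-8-oxo-3,4-dihydro-8H-isochromen-7-yl]methyl}-3,4,5-trimethyl-3,4-dihydro-1H-isochromen-1-one, via ethoxy acetal tetraol 21 (not isolated)
Conditions: H2O2 (30% aq.), K2CO3, THF/H2O, 0 °C → rt; then 1 M HCl, THF, rt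
Reagents that add atoms: hydrogen peroxide, OO
Why: Hydroperoxide oxidation of the aryl boronate (1,2-aryl shift from boron to oxygen) with concurrent cleavage of the aryl acetates should give the 1-ethoxy acetal tetraol, which on acidification ionises at the acetal carbon and loses ethanol to the quinone methide.

**Compound list**

1 | ethyl (3R)-3-hydroxybutanoate | C[C@@H](O)CC(=O)OCC | starting material
2 | ethyl (2R,3R)-3-hydroxy-2-methylbutanoate | C[C@@H](O)[C@@H](C)C(=O)OCC | intermediate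
3 | ethyl (2R,3R)-2-methyl-3-[(triethylsilyl)oxy]butanoate | C[C@@H](O[Si](CC)(CC)CC)[C@@H](C)C(=O)OCC | intermediate
4 | (2R,3R)-N-methoxy-N,2-dimethyl-3-[(triethylsilyl)oxy]butanamide | C[C@@H](O[Si](CC)(CC)CC)[C@@H](C)C(=O)N(C)OC | intermediate
5 | methyl 3-oxopentanoate | CCC(=O)CC(=O)OC | starting material
6 | methyl (6R,7R)-4,6-dimethyl-3,5-dioxo-7-[(triethylsilyl)oxy]octanoate (C4 epimers and enol forms) | C[C@@H](O[Si](CC)(CC)CC)[C@@H](C)C(=O)C(C)C(=O)CC(=O)OC | intermediate (not isolated)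
7 | 4-hydroxy-5-methyl-6-{(2R,3R)-3-[(triethylsilyl)oxy]butan-2-yl}-2H-pyran-2-one | C[C@@H](O[Si](CC)(CC)CC)[C@@H](C)C1=C(C)C(O)=CC(=O)O1 | intermediate
8 | 2,2,6-trimethyl-4H-1,3-dioxin-4-one | CC1=CC(=O)OC(C)(C)O1 | starting material
9 | 2,2-dimethyl-6-(2-oxobutyl)-4H-1,3-dioxin-4-one | CCC(=O)CC1=CC(=O)OC(C)(C)O1 | intermediate
10 | 6-{(5R,6R)-3,5-dimethyl-2,4-dioxo-6-[(triethylsilyl)oxy]heptyl}-2,2-dimethyl-4H-1,3-dioxin-4-one (epimers at chain C3) | C[C@@H](O[Si](CC)(CC)CC)[C@@H](C)C(=O)C(C)C(=O)CC1=CC(=O)OC(C)(C)O1 | intermediate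
11 | 7-hydroxy-2,2,6-trimethyl-5-{(2S,3R)-3-[(triethylsilyl)oxy]butan-2-yl}-4H-1,3-benzodioxin-4-one | C[C@@H](O[Si](CC)(CC)CC)[C@@H](C)c1c(C)c(O)cc2OC(C)(C)OC(=O)c12 | intermediate (not isolated)
12 | (3R,4S)-6,8-dihydroxy-3,4,5-trimethyl-3,4-dihydro-1H-isochromen-1-one | c1c(O)c(C)c2c(c1O)C(=O)O[C@H](C)[C@H]2C | intermediate
13 | (3R,4S)-7-[(dimethylamino)methyl]-6,8-dihydroxy-3,4,5-trimethyl-3,4-dihydro-1H-isochromen-1-one | CN(C)Cc1c(O)c(C)c2c(c1O)C(=O)O[C@H](C)[C@H]2C | intermediate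
14 | (3R,4S)-8-hydroxy-3,4,5-trimethyl-7-methylidene-3,4-dihydro-1H-isochromene-1,6(7H)-dione (ortho-quinone methide) | C=C1C(=O)C(C)=C2C(=C1O)C(=O)O[C@H](C)[C@H]2C | intermediate (not isolated)
15 | 3-{[(3R,4S)-6,8-dihydroxy-3,4,5-trimethyl-1-oxo-3,4-dihydro-1H-isochromen-7-yl]methyl}-4-hydroxy-5-methyl-6-{(2R,3R)-3-[(triethylsilyl)oxy]butan-2-yl}-2H-pyran-2-one | C[C@@H](O[Si](CC)(CC)CC)[C@@H](C)C1=C(C)C(O)=C(Cc2c(O)c(C)c3c(c2O)C(=O)O[C@H](C)[C@H]3C)C(=O)O1 | intermediate
16 | (3R,4S)-7-[(4-acetoxy-5-methyl-2-oxo-6-{(2R,3R)-3-[(triethylsilyl)oxy]butan-2-yl}-2H-pyran-3-yl)methyl]-3,4,5-trimethyl-1-oxo-3,4-dihydro-1H-isochromene-6,8-diyl diacetate | C[C@@H](O[Si](CC)(CC)CC)[C@@H](C)C1=C(C)C(OC(C)=O)=C(Cc2c(OC(C)=O)c(C)c3c(c2OC(C)=O)C(=O)O[C@H](C)[C@H]3C)C(=O)O1 | intermediate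
17 | 2-(3,3-diethoxyprop-1-yn-1-yl)-4,4,5,5-tetramethyl-1,3,2-dioxaborolane | CCOC(OCC)C#CB1OC(C)(C)C(C)(C)O1 | starting material
18 | (3R,4S)-7-{[4-acetoxy-6-((2R,3R)-3-{[1-ethoxy-3-(4,4,5,5-tetramethyl-1,3,2-dioxaborolan-2-yl)prop-2-yn-1-yl]oxy}butan-2-yl)-5-methyl-2-oxo-2H-pyran-3-yl]methyl}-3,4,5-trimethyl-1-oxo-3,4-dihydro-1H-isochromene-6,8-diyl diacetate (acetal epimers) | C[C@@H](OC(OCC)C#CB1OC(C)(C)C(C)(C)O1)[C@@H](C)C1=C(C)C(OC(C)=O)=C(Cc2c(OC(C)=O)c(C)c3c(c2OC(C)=O)C(=O)O[C@H](C)[C@H]3C)C(=O)O1 | intermediate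
19 | 2-oxabicyclo[2.2.2]octa-5,7-dien-3-one cycloadduct of 18 (lactone bridge from C7 to C4a, dihydropyran fused at C4a–C8a) | C[C@H]1OC(OCC)C2=C(B3OC(C)(C)C(C)(C)O3)C3(Cc4c(OC(C)=O)c(C)c5c(c4OC(C)=O)C(=O)O[C@H](C)[C@H]5C)C(=O)OC2(C(C)=C3OC(C)=O)[C@@H]1C | intermediate (not isolated)
20 | (3R,4S)-7-{[(3R,4S)-6-acetoxy-1-ethoxy-3,4,5-trimethyl-8-(4,4,5,5-tetramethyl-1,3,2-dioxaborolan-2-yl)-3,4-dihydro-1H-isochromen-7-yl]methyl}-3,4,5-trimethyl-1-oxo-3,4-dihydro-1H-isochromene-6,8-diyl diacetate (acetal epimers) | C[C@H]1OC(OCC)c2c(B3OC(C)(C)C(C)(C)O3)c(Cc4c(OC(C)=O)c(C)c5c(c4OC(C)=O)C(=O)O[C@H](C)[C@H]5C)c(OC(C)=O)c(C)c2[C@@H]1C | intermediate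
21 | (3R,4S)-7-{[(3R,4S)-1-ethoxy-6,8-dihydroxy-3,4,5-trimethyl-3,4-dihydro-1H-isochromen-7-yl]methyl}-6,8-dihydroxy-3,4,5-trimethyl-3,4-dihydro-1H-isochromen-1-one (acetal epimers) | C[C@H]1OC(OCC)c2c(O)c(Cc3c(O)c(C)c4c(c3O)C(=O)O[C@H](C)[C@H]4C)c(O)c(C)c2[C@@H]1C | intermediate (not isolated)
22 | dicitrinone G | CC1=C2C(=CO[C@H](C)[C@H]2C)C(=O)C(Cc2c(O)c(C)c3c(c2O)C(=O)O[C@H](C)[C@H]3C)=C1O | target

**Summary**

Total step count: 13.
Longest linear sequence: 11 steps (1, 2, 3, 6, 7, 8, 9, 10, 11, 12, 13).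

Steps most likely to fail:

Step 12. Both bond-forming termini are fully substituted, so the cycloaddition may be slow enough for thermal loss of the alkynyl C–B bond and fragmentation of the acetal to win. Fallback, setting out from 7 and returning at 22: run the cycloaddition before the methylene bridge is made, while pyrone C3 still carries hydrogen. Acetylate 7 (Ac2O, pyridine) to 5-methyl-2-oxo-6-{(2R,3R)-3-[(triethylsilyl)oxy]butan-2-yl}-2H-pyran-4-yl acetate F1. Exchange its silyl ether with 17 (Me3SiOTf cat.) to the tethered alkynylboronate acetal F2. Heat (o-dichlorobenzene, 160 °C) so that the oxabicyclooctadienone cycloadduct F3 loses CO2 to the aryl boronate F4. Oxidise and deacetylate (H2O2, K2CO3) to (3R,4S)-1-ethoxy-3,4,5-trimethyl-3,4-dihydro-1H-isochromene-6,8-diol F5, and acidify to the monomeric quinone methide (3R,4S)-6-hydroxy-3,4,5-trimethyl-3,4-dihydro-8H-isochromen-8-one F6. Its nucleophilic C7 is then joined to the ortho-quinone methide 14, released from 13 in hot toluene, which gives 22 directly.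

Step 11. The boryl-substituted alkynyl acetal may ionise sluggishly, with double exchange of the acetal or loss of the C–B bond under the Lewis acid. Fallback, setting out from 16 and returning at 18: replace the Lewis-acid exchange by a base-buffered alkylation of the free alcohol. Cleave the silyl ether of 16 with HF·pyridine (THF, 0 °C) to the secondary alcohol (3R,4S)-7-({4-acetoxy-6-[(2R,3R)-3-hydroxybutan-2-yl]-5-methyl-2-oxo-2H-pyran-3-yl}methyl)-3,4,5-trimethyl-1-oxo-3,4-dihydro-1H-isochromene-6,8-diyl diacetate F7. Convert 17 with acetyl chloride and ZnBr2 (cat.) into the α-chloro ether 2-(3-chloro-3-ethoxyprop-1-yn-1-yl)-4,4,5,5-tetramethyl-1,3,2-dioxaborolane F8. Combine F7 and F8 with iPr2NEt in CH2Cl2 at 0 °C to reach 18.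

Step 9. The transient ortho-quinone methide may self-condense, or the pyrone may be alkylated on oxygen instead of carbon. Fallback, setting out from 12 (with 7) and returning at 15: form the bridge by reductive alkylation instead of quinone-methide capture. Ortho-formylate 12 (MgCl2, Et3N, paraformaldehyde, MeCN, reflux) to (3R,4S)-6,8-dihydroxy-3,4,5-trimethyl-1-oxo-3,4-dihydro-1H-isochromene-7-carbaldehyde F9. Condense it with 7 under L-proline catalysis to the 3-arylidene-pyran-2,4-dione F10, and reduce this in the same flask with the Hantzsch ester (diethyl 2,6-dimethyl-1,4-dihydropyridine-3,5-dicarboxylate) by conjugate hydride transfer, which gives 15.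

**Further compounds**

F1 | step 12 | 5-methyl-2-oxo-6-{(2R,3R)-3-[(triethylsilyl)oxy]butan-2-yl}-2H-pyran-4-yl acetate | C[C@@H](O[Si](CC)(CC)CC)[C@@H](C)C1=C(C)C(OC(C)=O)=CC(=O)O1
F2 | step 12 | 6-[(2R,3R)-3-{[1-ethoxy-3-(4,4,5,5-tetramethyl-1,3,2-dioxaborolan-2-yl)prop-2-yn-1-yl]oxy}butan-2-yl]-5-methyl-2-oxo-2H-pyran-4-yl acetate (acetal epimers) | C[C@@H](OC(OCC)C#CB1OC(C)(C)C(C)(C)O1)[C@@H](C)C1=C(C)C(OC(C)=O)=CC(=O)O1
F3 | step 12 | 2-oxabicyclo[2.2.2]octa-5,7-dien-3-one cycloadduct of F2 | C[C@H]1OC(OCC)C2=C(B3OC(C)(C)C(C)(C)O3)C3C(=O)OC2(C(C)=C3OC(C)=O)[C@@H]1C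
F4 | step 12 | (3R,4S)-1-ethoxy-3,4,5-trimethyl-8-(4,4,5,5-tetramethyl-1,3,2-dioxaborolan-2-yl)-3,4-dihydro-1H-isochromen-6-yl acetate (acetal epimers) | C[C@H]1OC(OCC)c2c(B3OC(C)(C)C(C)(C)O3)cc(OC(C)=O)c(C)c2[C@@H]1C
F5 | step 12 | (3R,4S)-1-ethoxy-3,4,5-trimethyl-3,4-dihydro-1H-isochromene-6,8-diol (acetal epimers) | C[C@H]1OC(OCC)c2c(O)cc(O)c(C)c2[C@@H]1C
F6 | step 12 | (3R,4S)-6-hydroxy-3,4,5-trimethyl-3,4-dihydro-8H-isochromen-8-one | CC1=C2C(=CO[C@H](C)[C@H]2C)C(=O)C=C1O
F7 | step 11 | (3R,4S)-7-({4-acetoxy-6-[(2R,3R)-3-hydroxybutan-2-yl]-5-methyl-2-oxo-2H-pyran-3-yl}methyl)-3,4,5-trimethyl-1-oxo-3,4-dihydro-1H-isochromene-6,8-diyl diacetate | C[C@@H](O)[C@@H](C)C1=C(C)C(OC(C)=O)=C(Cc2c(OC(C)=O)c(C)c3c(c2OC(C)=O)C(=O)O[C@H](C)[C@H]3C)C(=O)O1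
F8 | step 11 | 2-(3-chloro-3-ethoxyprop-1-yn-1-yl)-4,4,5,5-tetramethyl-1,3,2-dioxaborolane | CCOC(Cl)C#CB1OC(C)(C)C(C)(C)O1
F9 | step 9 | (3R,4S)-6,8-dihydroxy-3,4,5-trimethyl-1-oxo-3,4-dihydro-1H-isochromene-7-carbaldehyde | O=Cc1c(O)c(C)c2c(c1O)C(=O)O[C@H](C)[C@H]2C
F10 | step 9 | 3-{[(3R,4S)-6,8-dihydroxy-3,4,5-trimethyl-1-oxo-3,4-dihydro-1H-isochromen-7-yl]methylidene}-5-methyl-6-{(2R,3R)-3-[(triethylsilyl)oxy]butan-2-yl}-2H-pyran-2,4(3H)-dione | C[C@@H](O[Si](CC)(CC)CC)[C@@H](C)C1=C(C)C(=O)C(=Cc2c(O)c(C)c3c(c2O)C(=O)O[C@H](C)[C@H]3C)C(=O)O1
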